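The route rests on reading ring A (C1 carbinol, C2, C3 gem-dimethyl, C4 bromide, C5, C6) as a hydrated homoallylic bromide, Br–C4–C5–C6=C1. This array is released from a 4,4-dimethylbicyclo[3.1.0]hex-2-ene: protonation at C2 gives a tertiary cyclopropylcarbinyl cation, the C4–C6 bond breaks, the five-membered ring becomes six-membered, and bromide enters neopentyl C4 with inversion. One operation therefore enlarges the ring and sets the hindered C–Br stereocentre. The precursor already holds all twenty carbons. It comes from a B-alkyl Suzuki coupling of an enantiopure cyclopropane-fused enol triflate with the bromo lactone of rings B, C and D, itself built by asymmetric Birch alkylation and a gold-catalysed enyne lactonisation.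

Key step: step 12

**Atom labels** (target numbering, used for all intermediates):
- Ring A = C1 (carbinol), C2, C3 (CMe2), C4 (CHBr), C5, C6.
- C7 = linking CH2.
- Ring B = C8 (CH bearing C7), C9, C10, C11 (quaternary), C12 (CH).
- Ring C = C11, C13 (CHBr), C14, C15, C16 (C(CH3)O), C12.
- Ring D = lactone C11–C17(=O)–O–C16–C12.
- The target is 1R,4R,8R,11R,12S,13R,16S.
- In 2 to 6 the carbinol or carbonyl carbon is C1, the CH2 is C2 and CMe2 is C3. The alkene (later cyclopropane) carbons are C4 (next to C3) and C6 (next to C1), and the cyclopropane CH2 is C5.

**Assumption:** the (R)-configured auxiliary is taken to steer the alkylation of step 6 to the face that gives 11S in 13. If the sense of induction is opposite, the equally available (S)-auxiliary is used and nothing else changes.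

Step 1
Reactants: 1 4,4-dimethylcyclopent-2-en-1-one
Product: 2 (R)-4,4-dimethylcyclopent-2-en-1-ol
Conditions: (S)-2-methyl-CBS-oxazaborolidine (10 mol %), BH3·SMe2, THF, −20 °C; MeOH quench
Reagents that add atoms: none
Why: Corey–Bakshi–Shibata reduction, in which the oxazaborolidine–borane complex binds the ketone with the alkene arm as the large group and delivers hydride in a 1,2-sense to one face, should set the R carbinol, the only catalyst-derived stereocentre of ring A.

Step 2
Reactants: 2 (R)-4,4-dimethylcyclopent-2-en-1-ol
Product: 3 (1S,2R,5R)-4,4-dimethylbicyclo[3.1.0]hexan-2-ol (hydroxyl cis to the cyclopropane CH2)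
Conditions: Et2Zn, CH2I2, CH2Cl2, −10 to 0 °C
Reagents that add atoms: diiodomethane, ICI
Why: In this hydroxyl-directed Simmons–Smith cyclopropanation the zinc alkoxide delivers CH2 to the alkene face syn to oxygen, so the carbinol configuration is relayed to C4 and C6.

Step 3
Reactants: 3 (1S,2R,5R)-4,4-dimethylbicyclo[3.1.0]hexan-2-ol
Product: 4 (1S,5R)-4,4-dimethylbicyclo[3.1.0]hexan-2-one
Conditions: Dess–Martin periodinane, pyridine, CH2Cl2, 0 °C to rt
Reagents that add atoms: none
Why: Buffered Dess–Martin oxidation removes the now redundant carbinol centre without ionising the acid-sensitive cyclopropyl carbinol.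

Step 4
Reactants: 4 (1S,5R)-4,4-dimethylbicyclo[3.1.0]hexan-2-one
Product: 6 (1S,5R)-4,4-dimethylbicyclo[3.1.0]hex-2-en-2-yl trifluoromethanesulfonate, via potassium enolate 5 (not isolated)
Conditions: KHMDS, THF, −78 °C; then PhNTf2, −78 to 0 °C
Reagents that add atoms: N-phenylbis(trifluoromethanesulfonimide), O=S(=O)(N(c1ccccc1)S(=O)(=O)C(F)(F)F)C(F)(F)F
Why: Enolisation can only occur towards C2 because the other alpha carbon (C6) is a cyclopropane bridgehead, and O-triflation of the enolate gives the alkenyl triflate with both cyclopropane stereocentres untouched.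

Step 5
Reactants: 7 2-methoxy-5-methylbenzoic acid; 8 (R)-2-(methoxymethyl)pyrrolidine
Product: 10 (R)-(2-methoxy-5-methylphenyl)[2-(methoxymethyl)pyrrolidin-1-yl]methanone, via 2-methoxy-5-methylbenzoyl chloride 9 (not isolated)
Conditions: (COCl)2, DMF (cat.), CH2Cl2, 0 °C to rt; then 8, Et3N, CH2Cl2, 0 °C
Reagents that add atoms: none
Why: Standard N-acylation through the acid chloride attaches the chiral auxiliary, whose stereocentre is not involved.

Step 6
Reactants: 10 (R)-(2-methoxy-5-methylphenyl)[2-(methoxymethyl)pyrrolidin-1-yl]methanone; 11 (4-bromobut-1-yn-1-yl)trimethylsilane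
Product: 13 [(R)-2-(methoxymethyl)pyrrolidin-1-yl][(1S)-2-methoxy-5-methyl-1-(4-trimethylsilylbut-3-yn-1-yl)cyclohexa-2,5-dien-1-yl]methanone (11S), via potassium amide dienolate 12 (not isolated)
Conditions: K, t-BuOH (1 equiv), NH3/THF, −78 °C; piperylene; then 11, −78 °C to rt
Reagents that add atoms: none
Why: Birch reduction at the ipso (C11) and para (C15) positions leaves methoxy and methyl on the two remaining double bonds, and the chelated potassium amide enolate is alkylated by the primary bromide on the face left open by the methoxymethyl arm (asymmetric Birch reduction–alkylation), which creates the quaternary stereocentre C11.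

Step 7
Reactants: 13 Birch alkylation product
Product: 15 (S)-2-(but-3-yn-1-yl)-4-methyl-2-{[(R)-2-(methoxymethyl)pyrrolidin-1-yl]carbonyl}cyclohex-3-en-1-one, via desilylated dienol ether 14 (not isolated)
Conditions: K2CO3 (cat.), MeOH, rt; then 1 M HCl, THF, rt (one pot)
Reagents that add atoms: water, O
Why: Base-catalysed methanolysis frees the terminal alkyne and mild acid hydrolysis of the enol ether unveils the C13 ketone, while the C12=C16 alkene cannot move into conjugation because C11 is quaternary.

Step 8
Reactants: 15 beta-keto amide
Product: 17 tricyclic keto lactone (rings B C D; C13 ketone; exocyclic C8=C7 methylene; 11S 12S 16S), via iminium ether acetate 16 (not isolated)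
Conditions: [(2-biphenylyl)(t-Bu)2P]Au(NCMe)SbF6 (5 mol %), AcOH (1.5 equiv), CH2Cl2, rt; then aq. NaHCO3
Reagents that add atoms: water, O
Why: Cationic monovalent gold activates the terminal alkyne for 5-exo-dig attack by C12 of the trisubstituted alkene (1,6-enyne cyclisation with internal oxygen trapping), the tertiary cation developing at C16 is captured on the opposite face by the amide oxygen held on C11 so that this anti addition fixes C12 and C16 from C11, protodeauration leaves the exocyclic methylene, and aqueous work-up hydrolyses the iminium ether to the lactone with release of the auxiliary.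

Step 9
Reactants: 17 tricyclic keto lactone
Product: 18 axial C13 alcohol of the tricyclic lactone (11S 12S 13S 16S)
Conditions: LiBH(s-Bu)3, THF, −78 °C; aq. work-up
Reagents that add atoms: none
Why: The bulky borohydride approaches the C13 ketone along the equatorial trajectory because the axial path is blocked by the axial C12–C8 bond, which should give the axial alcohol, and the lactone is not attacked at −78 °C.

Step 10
Reactants: 18 axial C13 alcohol
Product: 19 bromo lactone with exocyclic C8=C7 methylene (11R 12S 13R 16S; bromine equatorial)
Conditions: CBr4, PPh3, toluene, 70 °C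
Reagents that add atoms: carbon tetrabromide, BrC(Br)(Br)Br
Why: In the Appel reaction the oxyphosphonium ion of the axial alcohol is displaced by bromide in an SN2 process with inversion to the equatorial bromide, a substitution known for axial alcohols next to a quaternary ring carbon, and cationic shifts are disfavoured by the acyl group on C11.

Step 11
Reactants: 19 bromo lactone; 6 (1S,5R)-4,4-dimethylbicyclo[3.1.0]hex-2-en-2-yl trifluoromethanesulfonate
Product: 21 coupled vinylcyclopropane (C1=C2 alkene; C4–C5–C6 cyclopropane; C7 joined to C1 and C8; 8R 11R 12S 13R 16S), via B-alkyl-9-BBN adduct 20 (not isolated)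
Conditions: 9-BBN, THF, rt; then 6, Pd(dppf)Cl2 (5 mol %), K3PO4 (3 M aq.), DMF, rt to 45 °C
Reagents that add atoms: none
Why: 9-BBN adds to the exocyclic methylene from the convex face (the face of C12–H, away from C16 and ring C), which puts hydrogen on C8 and sets 8R, and the primary alkylborane then couples with the alkenyl triflate under divalent-palladium precatalysis (B-alkyl Suzuki–Miyaura coupling) without touching the hindered equatorial bromide or the lactone.

Step 12
Reactants: 21 coupled vinylcyclopropane
Product: 23 ring-enlarged dibromide (ring A as C1=C6 cyclohexene; 4R bromide; 8R 11R 12S 13R 16S), via cyclopropylcarbinyl cation bromide 22 (not isolated)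
Conditions: HBr (33 % in AcOH, 1.05 equiv), n-Bu4NBr (2 equiv), CH2Cl2, −60 to −20 °C
Reagents that add atoms: hydrogen bromide, Br
Why: HBr protonates the only alkene at C2 to give the tertiary, cyclopropane-stabilised cation 22 at C1, whose charge is shared with C4 and C5 through the two cyclopropane bonds at C6, and bromide attacks C4 opposite the C4–C6 bond while that bond becomes the C1=C6 double bond. The closest known reactions are the Julia homoallylic bromide synthesis from cyclopropyl carbinols and the acid-induced opening of thujene and sabinene to terpinen-4-yl derivatives, in which the same zero-bridge cleavage turns a bicyclo[3.1.0]hexane into a cyclohexene. No ring is closed by a new ring bond: ring A arises because loss of the bond shared by the three- and five-membered rings inserts C5 between C4 and C6, so five ring atoms become six. The one new stereocentre, C4, is controlled by inversion at the cyclopropane carbon, whose configuration was relayed from the carbinol of 2 through the directed cyclopropanation. The step needs cleavage of C6–C4 rather than C6–C5 and capture faster than methyl migration from C3; the secondary C4 carries more charge than the primary C5, zero-bridge cleavage relieves the strain of both small rings, and a high bromide concentration in a non-polar medium at low temperature favours concerted capture. A second addition of HBr is held back because the vinylcyclopropane is far more basic than the product alkene and only one equivalent of acid is offered.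

Step 13
Reactants: 23 ring-enlarged dibromide
Product: 25 target CNP0282702.1 (1R,4R,8R,11R,12S,13R,16S), via acetoxymercurial 24 (not isolated)
Conditions: Hg(OAc)2, THF/H2O, 0 °C to rt; then NaBH4, aq. NaOH, 0 °C
Reagents that add atoms: water, O
Why: In this oxymercuration–demercuration the mercurinium ion forms on the face opposite the axial C3 methyl group and water opens it at the tertiary C1 in the trans-diaxial (Fürst–Plattner) sense of the half-chair with equatorial bromine, which should place the C1 hydroxyl axial and cis to the C4 bromine (1R), and NaBH4 then replaces mercury by hydrogen without reducing the bromides or the lactone.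

**Compound list**

1 | 4,4-dimethylcyclopent-2-en-1-one | CC1(C)CC(=O)C=C1 | starting material
2 | (R)-4,4-dimethylcyclopent-2-en-1-ol | O[C@@H]1CC(C)(C)C=C1 | intermediate
3 | (1S,2R,5R)-4,4-dimethylbicyclo[3.1.0]hexan-2-ol | O[C@@H]1CC(C)(C)[C@@H]2C[C@H]12 | intermediate
4 | (1S,5R)-4,4-dimethylbicyclo[3.1.0]hexan-2-one | O=C1CC(C)(C)[C@@H]2C[C@H]12 | intermediate
5 | potassium enolate of 4 | [K+].[O-]C1=CC(C)(C)[C@@H]2C[C@H]12 | intermediate
6 | (1S,5R)-4,4-dimethylbicyclo[3.1.0]hex-2-en-2-yl trifluoromethanesulfonate | O=S(=O)(OC1=CC(C)(C)[C@@H]2C[C@H]12)C(F)(F)F | intermediate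
7 | 2-methoxy-5-methylbenzoic acid | COc1ccc(C)cc1C(=O)O | starting material
8 | (R)-2-(methoxymethyl)pyrrolidine | COC[C@H]1CCCN1 | starting material
9 | 2-methoxy-5-methylbenzoyl chloride | COc1ccc(C)cc1C(=O)Cl | intermediate
10 | (R)-(2-methoxy-5-methylphenyl)[2-(methoxymethyl)pyrrolidin-1-yl]methanone | COC[C@H]1CCCN1C(=O)c1cc(C)ccc1OC | intermediate
11 | (4-bromobut-1-yn-1-yl)trimethylsilane | C[Si](C)(C)C#CCCBr | starting material
12 | potassium amide dienolate from Birch reduction of 10 | [K+].[O-]C(N1CCC[C@@H]1COC)=C1C=C(C)CC=C1OC | intermediate
13 | Birch alkylation product (11S) | C[Si](C)(C)C#CCC[C@]1(C(=O)N2CCC[C@@H]2COC)C=C(C)CC=C1OC | intermediate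
14 | desilylated dienol ether (11S) | C#CCC[C@]1(C(=O)N2CCC[C@@H]2COC)C=C(C)CC=C1OC | intermediate
15 | beta-keto amide (11S) | C#CCC[C@]1(C(=O)N2CCC[C@@H]2COC)C=C(C)CCC1=O | intermediate
16 | iminium ether acetate | C=C1CC[C@@]23C(=[N+]4CCC[C@@H]4COC)O[C@@](C)(CCC2=O)[C@@H]13.CC(=O)[O-] | intermediate
17 | tricyclic keto lactone (11S,12S,16S) | C=C1CC[C@@]23C(=O)O[C@@](C)(CCC2=O)[C@@H]13 | intermediate
18 | axial C13 alcohol (11S,12S,13S,16S) | C=C1CC[C@@]23C(=O)O[C@@](C)(CC[C@@H]2O)[C@@H]13 | intermediate
19 | bromo lactone (11R,12S,13R,16S) | C=C1CC[C@@]23C(=O)O[C@@](C)(CC[C@H]2Br)[C@@H]13 | intermediate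
20 | B-alkyl-9-BBN adduct of 19 (C8–H on the face of C12–H) | C(B1C2CCCC1CCC2)[C@H]1CC[C@@]23C(=O)O[C@@](C)(CC[C@H]2Br)[C@@H]13 | intermediate
21 | coupled vinylcyclopropane | CC1(C)C=C(C[C@H]3CC[C@@]45C(=O)O[C@@](C)(CC[C@H]4Br)[C@@H]35)[C@H]2C[C@@H]12 | intermediate
22 | cyclopropylcarbinyl cation bromide | CC1(C)C[C+](C[C@H]3CC[C@@]45C(=O)O[C@@](C)(CC[C@H]4Br)[C@@H]35)[C@H]2C[C@@H]12.[Br-] | intermediate
23 | ring-enlarged dibromide (C1=C6 alkene, 4R) | CC1(C)CC(C[C@H]2CC[C@@]34C(=O)O[C@@](C)(CC[C@H]3Br)[C@@H]24)=CC[C@H]1Br | intermediate
24 | acetoxymercurial (C6–Hg trans to C1–OH) | CC1(C)C[C@](O)(C[C@H]2CC[C@@]34C(=O)O[C@@](C)(CC[C@H]3Br)[C@@H]24)[C@H]([Hg]OC(C)=O)C[C@H]1Br | intermediate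
25 | CNP0282702.1 | CC1(C)C[C@](O)(C[C@H]2CC[C@@]34C(=O)O[C@@](C)(CC[C@H]3Br)[C@@H]24)CC[C@H]1Br | target

**Total steps:** 13. **Longest linear sequence:** 9 (steps 5 to 13, from 7).

**Steps most likely to fail**

**Step 12.** As positive charge builds at the neopentyl C4, bromide capture may be outrun by methyl migration from C3 or by attack at the cyclopropane CH2. The product alkene may also take up a second HBr. The fallback sets out from 21 and comes back at 23. It separates ring enlargement from C–Br bond formation.
- Solvolysis of 21 in aqueous dioxane with catalytic HClO4 is the thujene-to-terpinen-4-ol type hydration. It runs under reversible conditions with the small nucleophile as solvent and should give the ring-enlarged homoallylic alcohol F1.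
- Dess–Martin oxidation then gives the beta,gamma-unsaturated ketone F2.
- Reagent-controlled reduction with (R)-2-methyl-CBS-oxazaborolidine and catecholborane (quaternary C3 as the large group) gives the C4-epimeric alcohol F3.
- An Appel reaction (CBr4, PPh3) converts F3 into 23 with inversion.

**Step 10.** Formation of the bulky oxyphosphonium ion at the axial, neopentyl hydroxyl may be slow. At the temperature it needs, anti elimination towards C14 may overtake substitution. The fallback sets out from 18 and comes back at 19. It separates activation from substitution.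
- Tf2O and pyridine in CH2Cl2 at −78 °C put a small leaving group on oxygen in the absence of any nucleophile, giving the axial C13 triflate F4.
- LiBr in acetone/CH2Cl2 between −20 °C and rt then displaces it with inversion, in a temperature range where elimination is slower.

**Step 8.** The cascade may stall through slow turnover of the gold catalyst in the presence of the basic amide and its hydrolysis products. It may also divert through competing 6-endo closure or alkyne hydration.

**Further compounds**

F1 | step 12 | ring-enlarged homoallylic alcohol (4R) | CC1(C)CC(C[C@H]2CC[C@@]34C(=O)O[C@@](C)(CC[C@H]3Br)[C@@H]24)=CC[C@H]1O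
F2 | step 12 | beta,gamma-unsaturated ketone (C4 ketone, C1=C6 alkene) | CC1(C)CC(C[C@H]2CC[C@@]34C(=O)O[C@@](C)(CC[C@H]3Br)[C@@H]24)=CCC1=O
F3 | step 12 | C4-epimeric alcohol (4S) | CC1(C)CC(C[C@H]2CC[C@@]34C(=O)O[C@@](C)(CC[C@H]3Br)[C@@H]24)=CC[C@@H]1O
F4 | step 10 | axial C13 triflate | C=C1CC[C@@]23C(=O)O[C@@](C)(CC[C@@H]2OS(=O)(=O)C(F)(F)F)[C@@H]13
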